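The constants belong to no real substance; the result is computed.

The ratio of J's two drains at the start, passage over G to E against pairing to J2, is 0.299, which gives the passage a starting share of 23.0% of the J lost.

J 0.80 M; Z 200 mM (held); G 80 mM; time 4.0 d

    Z ⇌ X, rate k1*(csat - [X]) (k1 = 0.029 min⁻¹, csat = 200 mM)
    J + G ⇌ G + E (K2 = 1.7, k2 = 0.040 L mol⁻¹ min⁻¹)
    X + G + E → G + Q (k3 = 1.1 L² mol⁻² min⁻¹)
    2 J → J2 (k4 = 0.0067 L mol⁻¹ min⁻¹)

- at 4.0 d, what has stopped the reaction, if anything has (it is still moving / no working catalyst is left / forward and back rates have come level / all of J has reacted)
- how much of the J has reacted by 4.0 d
- how much Q there is at 4.0 d, in percent of the J charged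

- in percentages every species weighs as the J in it: one J2 counts as two
- for a step with 2 of a species take k times the square, and two of it per event
- at the start none of X is dissolved
- the reaction counts as stopped when no species that holds the J changes by six tenths of a point or more over the second half of the time
- run time (flask): 4.0 d

Yet I reckon a much larger fraction of the charge through E, and the two numbers seem not to fit. They do fit. The passage is pseudo-first-order in J, with G standing on both sides of its steps, while pairing goes with the square of the fraction of J left. So the ratio at any moment is the starting ratio over that fraction, and it rises as J falls. Summed over the charge, with s the ratio, the fraction through E is s·ln(1+1/s), which is 43.9%, more than the starting share.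

Now I go round again, since E can return to J. X fills in about 34.5 min, faster than the forward half-life of J in the passage, 0.15 d, so I take X at saturation. Then 9.66% of E goes back, and G cancels from that share. The ratio falls to 0.270, and I carry this as the split number, the net first-order loss of J over its pairing constant times the charge. Put back in, it gives 41.8% as Q. That half-life is short against 4.0 d, so I expect hardly any J left at that time, since pairing adds to this first-order loss.

The forecast says all of J has reacted, with 100% reacted and 41% as Q, “leaving roughly 40% as Q and the rest as J2”, against my 41.8%.

The simulation gives all of J has reacted, with 100% reacted and 41.7% as Q. In this flask the passage to E ran while J lasted, half of it done by 0.0890 d, with X already at 0.194 M and J down to 4.98% by 0.400 d. Q then rose from 36.1% to 41.7% by 2.00 d, while J2 stood at 58.3%. The backward share reads 11% where I took 9.66%. With G at 0.20 M the split number becomes 0.674, which reckons to 61.3%. That neighbour flask ends with 39.6% as J2 and 60.4% as Q.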